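Numbering follows a chroman-4-one (O1, C2, C3, C4, C4a, C5, C6, C7, C8, C8a); C1' and C2' are the first two carbons of the C11 chain on C6. The last bond made is C6–prenyl, by catalyst-controlled dearomative prenylation of a 5,7-dihydroxychromanone acid, which sets C6.
Ring A (C4a, C5, C6, C7, C8, C8a) is cut at C4a–C5 and C6–C7: a ketene C5=C6, released by Wolff rearrangement of a diazoketone that carries C2', is annulated onto the C4a=C8a–C8–C7 unit of a pyranone-substituted 3-phenylglutaric anhydride.
Enabling feature: C5, C6 and C7 are a cyclic β-diketone next to the C4 acyl group, so C6–C7 is a Claisen bond (enol carbon to acyl carbon). C8–H lies between C7 and the vinylogous ester C8a=C4a–C4=O, and the side-chain carboxyl is 1,5 to C7, so C7 and that carboxyl can be held as one six-membered cyclic anhydride that is acyl donor and protecting group at once.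
Order of rings: dihydropyranone (O1–C8a, 2,3-cis from a syn-aldol triketide) first; the temporary anhydride ring second (benzylic centre from an iminium Michael addition); benzene ring A last by closure of C6–C7; then dearomatisation.

Key step: step 10

Remark: the target is an enolised cyclic β-triketone; the tautomer of the given SMILES is written for 25 and all tautomers are treated as the same compound.

Step 1
Reactants: 1 (4S)-4-benzyl-3-propanoyl-1,3-oxazolidin-2-one; 2 acetaldehyde
Product: 3 (4S)-4-benzyl-3-[(2S,3R)-3-hydroxy-2-methylbutanoyl]-1,3-oxazolidin-2-one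
Conditions: Bu2BOTf, i-Pr2NEt, CH2Cl2, −78 → 0 °C; 2, −78 °C; pH 7 buffer, MeOH, 30% H2O2
Reagents that add atoms: none
Why: Evans syn-aldol reaction: the Z-boron enolate adds through a closed chair (Zimmerman–Traxler) transition state on the enolate face left open by the benzyl group of the auxiliary, which should set the (2S,3R) syn pair that becomes C3 and C2 of the pyranone.

Step 2
Reactants: 3 (4S)-4-benzyl-3-[(2S,3R)-3-hydroxy-2-methylbutanoyl]-1,3-oxazolidin-2-one
Product: 4 (2S,3R)-3-hydroxy-N-methoxy-N,2-dimethylbutanamide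
Conditions: MeNHOMe·HCl, AlMe3, CH2Cl2, −15 → 0 °C; aq. Rochelle salt
Reagents that add atoms: N,O-dimethylhydroxylamine hydrochloride, CNOC.Cl
Why: Weinreb amide formation by aluminium amide transamidation of the imide, a standard release of aldol adducts in which the hydroxyl is masked as its aluminium alkoxide and neither stereocentre is touched.

Step 3
Reactants: 4 (2S,3R)-3-hydroxy-N-methoxy-N,2-dimethylbutanamide; 5 tert-butyl 3-oxobutanoate
Product: 7 tert-butyl 2-[(2R,3S)-2,3-dimethyl-4-oxo-3,4-dihydro-2H-pyran-6-yl]acetate, via diketo ester 6 (not isolated)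
Conditions: 5 (3.2 equiv), NaH, then n-BuLi, THF, 0 °C; 4, −78 → 0 °C; AcOH; then p-TsOH·H2O (cat.), CH2Cl2, rt
Reagents that add atoms: none
Why: Claisen-type γ-acylation of the acetoacetate dianion by the Weinreb amide (the chelated tetrahedral adduct prevents over-addition and excess dianion absorbs the hydroxyl proton), then acid-catalysed cyclodehydration in which the hydroxyl can reach only the C3 ketone of 6 through a six-membered ring, with retention at the carbinol carbon so that syn becomes 2,3-cis.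

Step 4
Reactants: 7 tert-butyl 2-[(2R,3S)-2,3-dimethyl-4-oxo-3,4-dihydro-2H-pyran-6-yl]acetate; 8 (E)-3-phenylprop-2-enal
Product: 9 tert-butyl (3R)-2-[(2R,3S)-2,3-dimethyl-4-oxo-3,4-dihydro-2H-pyran-6-yl]-5-oxo-3-phenylpentanoate (C2 epimers)
Conditions: (S)-2-[diphenyl(trimethylsilyloxy)methyl]pyrrolidine (10 mol %), PhCO2H (10 mol %), EtOH, 0 °C → rt; used crude
Reagents that add atoms: none
Why: Iminium-catalysed Michael addition of a vinylogous malonate-type C–H acid: the (S)-configured catalyst shields the Re face of the β-carbon of the E-iminium ion, so the carbanion (the later C8) should add to the Si face and set the benzylic centre (R in 9, the arrangement that is S in the target), while C8 itself forms as an inconsequential epimer mixture.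

Step 5
Reactants: 9 tert-butyl (3R)-2-[(2R,3S)-2,3-dimethyl-4-oxo-3,4-dihydro-2H-pyran-6-yl]-5-oxo-3-phenylpentanoate
Product: 10 (3R)-5-tert-butoxy-4-[(2R,3S)-2,3-dimethyl-4-oxo-3,4-dihydro-2H-pyran-6-yl]-5-oxo-3-phenylpentanoic acid (C4 epimers)
Conditions: NaClO2, NaH2PO4, 2-methylbut-2-ene, t-BuOH/H2O, 0 °C → rt
Reagents that add atoms: sodium chlorite, [Na+].[O-]Cl=O
Why: Pinnick oxidation, selective for the aldehyde in the presence of the vinylogous ester and the tert-butyl ester, with 2-methylbut-2-ene removing the hypochlorous acid formed.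

Step 6
Reactants: 10 (3R)-5-tert-butoxy-4-[(2R,3S)-2,3-dimethyl-4-oxo-3,4-dihydro-2H-pyran-6-yl]-5-oxo-3-phenylpentanoic acid
Product: 12 (4R)-3-[(2R,3S)-2,3-dimethyl-4-oxo-3,4-dihydro-2H-pyran-6-yl]-4-phenyloxane-2,6-dione (C3 epimers), via diacid 11 (not isolated)
Conditions: TFA/CH2Cl2 (1:3), 0 °C → rt; concentrate; DCC (1.05 equiv), CH2Cl2, 0 °C; filter; used crude
Reagents that add atoms: none
Why: Acidolysis of the tert-butyl ester followed by carbodiimide dehydration of the 1,5-diacid, which closes the six-membered cyclic (glutaric) anhydride and leaves C3–H of the pyranone untouched because no base is present.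

Step 7
Reactants: 13 2-methylhexa-1,5-diene; 14 but-3-en-2-one
Product: 15 (3E)-7-methylocta-3,7-dien-2-one
Conditions: second-generation Grubbs catalyst (3 mol %), 14 (3 equiv), CH2Cl2, 40 °C
Reagents that add atoms: none
Why: Olefin cross-metathesis between the monosubstituted alkene and the electron-poor enone partner, which should be E-selective and leaves the 1,1-disubstituted alkene alone (ring-closing metathesis would need a cyclobutene).

Step 8
Reactants: 15 (3E)-7-methylocta-3,7-dien-2-one; 16 (2-methylprop-1-en-1-yl)boronic acid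
Product: 17 (4S)-7-methyl-4-(2-methylprop-1-en-1-yl)oct-7-en-2-one
Conditions: [Rh(acac)(C2H4)2] (3 mol %), (R)-BINAP (3.3 mol %), 16 (2.5 equiv), 1,4-dioxane/H2O (10:1), 100 °C
Reagents that add atoms: none
Why: Hayashi–Miyaura reaction (rhodium-catalysed asymmetric 1,4-addition of an alkenylboronic acid to an acyclic E-enone); by the established facial model the (R)-BINAP complex should deliver the alkenyl group to the face that makes C4 (the later C2') S.

Step 9
Reactants: 17 (4S)-7-methyl-4-(2-methylprop-1-en-1-yl)oct-7-en-2-one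
Product: 19 (4S)-1-diazo-7-methyl-4-(2-methylprop-1-en-1-yl)oct-7-en-2-one, via trifluoroacetyl ketone 18 (not isolated)
Conditions: LiN(SiMe3)2, THF, −78 °C; CF3CO2CH2CF3; then MsN3, Et3N, H2O, MeCN, rt
Reagents that add atoms: methanesulfonyl azide, CS(=O)(=O)N=[N+]=[N-]; 2,2,2-trifluoroethyl trifluoroacetate, FC(F)(F)COC(=O)C(F)(F)F (its atoms are carried only by intermediate 18)
Why: Detrifluoroacetylative diazo transfer: the kinetic methyl enolate is trifluoroacetylated and the activated 1,3-diketone takes the diazo group from the sulfonyl azide with loss of the trifluoroacetyl group, the β-stereocentre being untouched.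

Step 10
Reactants: 12 (4R)-3-[(2R,3S)-2,3-dimethyl-4-oxo-3,4-dihydro-2H-pyran-6-yl]-4-phenyloxane-2,6-dione; 19 (4S)-1-diazo-7-methyl-4-(2-methylprop-1-en-1-yl)oct-7-en-2-one
Product: 23 (3S)-3-[(2R,3S)-5,7-dihydroxy-2,3-dimethyl-6-[(2S)-5-methyl-2-(2-methylprop-1-en-1-yl)hex-5-en-1-yl]-4-oxo-3,4-dihydro-2H-chromen-8-yl]-3-phenylpropanoic acid, via alkylketene 20 (not isolated), via acyl anhydride 21 (not isolated), via dienylketene acid 22 (not isolated)
Conditions: 12, Mg(OTf)2 (2 equiv), Et3N (4 equiv), THF, 0 °C; 19 (1.3 equiv, slow addition), CF3CO2Ag (10 mol %), 0 → 20 °C, dark; then 45 °C; 1 M citric acid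
Reagents that add atoms: none
Why: Proposed new method: a vinylogous Tamura-type [4+2] benzannulation with a ketene as the two-carbon partner, in which silver-catalysed Wolff rearrangement of 19 (1,2-shift of the C1' methylene to the diazo carbon, which becomes C6) gives ketene 20, the magnesium dienolate of 12 (deprotonated at C8, nucleophilic at the unhindered vinylogous carbon C4a) adds to the ketene carbonyl carbon (C5) as in magnesium-enolate C-acylations to give 21, and base-induced E1cB opening of the anhydride at C8 unmasks C7 as dienylketene 22 together with the side-chain carboxylate. The closest known reactions are the Tamura annulation of homophthalic anhydrides, the trapping of Wolff ketenes by nucleophiles, the magnesium-templated Claisen cyclisation of triketides to acylphloroglucinols and the 6π ring closure of dienylketenes to phenols. Ring A closes at C6–C7 by thermal disrotatory 6π-electrocyclisation of the C5 enol(ate) form of 22 (equivalently a 6-(enolendo)-exo-trig C-acylation), and tautomerisation of the cyclohexadienone to the phenol makes the closure irreversible. No stereocentre is created (C6–H is lost on aromatisation) and the step is stereoconvergent at C8, because both C8 epimers of 12 pass through the same planar dienolate, while C2, C3, the benzylic carbon and C2' are not touched. The selectivity needed is C4a- over C8- and O-acylation and then C6–C7 over O–C7 closure (which would give an α-pyranone): C8 is a hindered tertiary site whose acylation product cannot be stabilised by enolisation, and the six-membered magnesium chelate of the C4 and C5 carbonyl oxygens turns the C5 oxygen away from C7 and presents C6 to it.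

Step 11
Reactants: 23 (3S)-3-[(2R,3S)-5,7-dihydroxy-2,3-dimethyl-6-[(2S)-5-methyl-2-(2-methylprop-1-en-1-yl)hex-5-en-1-yl]-4-oxo-3,4-dihydro-2H-chromen-8-yl]-3-phenylpropanoic acid; 24 3-methylbut-2-en-1-yl acetate
Product: 25 (3S)-3-[(2R,3S,6S)-4-hydroxy-2,3-dimethyl-6-(3-methylbut-2-en-1-yl)-6-[(2S)-5-methyl-2-(2-methylprop-1-en-1-yl)hex-5-en-1-yl]-5,7-dioxo-3,5,6,7-tetrahydro-2H-chromen-8-yl]-3-phenylpropanoic acid (CNP0155375.1)
Conditions: Pd2(dba)3 (2.5 mol %), trans-N,N'-(cyclohexane-1,2-diyl)bis[2-(diphenylphosphanyl)benzamide] (7.5 mol %) of the handedness that delivers (6S)-25, 24 (1.5 equiv), Et3N (2.2 equiv), THF, 0 °C → rt; 1 M citric acid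
Reagents that add atoms: none
Why: Tsuji–Trost-type asymmetric allylic dearomatisation: the C7 phenoxide attacks the π-prenyl palladium complex through C6 (the carbon between the two oxygenated carbons) at the unsubstituted allyl terminus, the chiral pocket of the ligand being relied on to select the C6 face that gives S (catalyst control, all other stereocentres are remote), and any prenyl ester of the carboxylate re-ionises under the catalyst.

Compound list
1 | (4S)-4-benzyl-3-propanoyl-1,3-oxazolidin-2-one | CCC(=O)N1[C@@H](Cc2ccccc2)COC1=O | starting material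
2 | acetaldehyde | CC=O | starting material
3 | (4S)-4-benzyl-3-[(2S,3R)-3-hydroxy-2-methylbutanoyl]-1,3-oxazolidin-2-one | O=C([C@@H](C)[C@@H](C)O)N1[C@@H](Cc2ccccc2)COC1=O | intermediate
4 | (2S,3R)-3-hydroxy-N-methoxy-N,2-dimethylbutanamide | CON(C)C(=O)[C@@H](C)[C@@H](C)O | intermediate
5 | tert-butyl 3-oxobutanoate | CC(=O)CC(=O)OC(C)(C)C | starting material
6 | tert-butyl (6S,7R)-7-hydroxy-6-methyl-3,5-dioxooctanoate | CC(C)(C)OC(=O)CC(=O)CC(=O)[C@@H](C)[C@@H](C)O | intermediate
7 | tert-butyl 2-[(2R,3S)-2,3-dimethyl-4-oxo-3,4-dihydro-2H-pyran-6-yl]acetate | CC(C)(C)OC(=O)CC1=CC(=O)[C@@H](C)[C@@H](C)O1 | intermediate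
8 | (E)-3-phenylprop-2-enal | O=C/C=C/c1ccccc1 | starting material
9 | tert-butyl (3R)-2-[(2R,3S)-2,3-dimethyl-4-oxo-3,4-dihydro-2H-pyran-6-yl]-5-oxo-3-phenylpentanoate (C2 epimers) | CC(C)(C)OC(=O)C(C1=CC(=O)[C@@H](C)[C@@H](C)O1)[C@@H](CC=O)c1ccccc1 | intermediate
10 | (3R)-5-tert-butoxy-4-[(2R,3S)-2,3-dimethyl-4-oxo-3,4-dihydro-2H-pyran-6-yl]-5-oxo-3-phenylpentanoic acid (C4 epimers) | CC(C)(C)OC(=O)C(C1=CC(=O)[C@@H](C)[C@@H](C)O1)[C@@H](CC(=O)O)c1ccccc1 | intermediate
11 | (3R)-2-[(2R,3S)-2,3-dimethyl-4-oxo-3,4-dihydro-2H-pyran-6-yl]-3-phenylpentanedioic acid (C2 epimers) | OC(=O)C(C1=CC(=O)[C@@H](C)[C@@H](C)O1)[C@@H](CC(=O)O)c1ccccc1 | intermediate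
12 | (4R)-3-[(2R,3S)-2,3-dimethyl-4-oxo-3,4-dihydro-2H-pyran-6-yl]-4-phenyloxane-2,6-dione (C3 epimers) | O=C1OC(=O)C[C@@H](c2ccccc2)C1C1=CC(=O)[C@@H](C)[C@@H](C)O1 | intermediate
13 | 2-methylhexa-1,5-diene | C=CCCC(C)=C | starting material
14 | but-3-en-2-one | C=CC(C)=O | starting material
15 | (3E)-7-methylocta-3,7-dien-2-one | CC(=O)/C=C/CCC(C)=C | intermediate
16 | (2-methylprop-1-en-1-yl)boronic acid | CC(C)=CB(O)O | starting material
17 | (4S)-7-methyl-4-(2-methylprop-1-en-1-yl)oct-7-en-2-one | C=C(C)CC[C@H](C=C(C)C)CC(C)=O | intermediate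
18 | (6S)-1,1,1-trifluoro-9-methyl-6-(2-methylprop-1-en-1-yl)dec-9-ene-2,4-dione | C=C(C)CC[C@H](C=C(C)C)CC(=O)CC(=O)C(F)(F)F | intermediate
19 | (4S)-1-diazo-7-methyl-4-(2-methylprop-1-en-1-yl)oct-7-en-2-one | C=C(C)CC[C@H](C=C(C)C)CC(=O)C=[N+]=[N-] | intermediate
20 | (4S)-7-methyl-4-(2-methylprop-1-en-1-yl)octa-1,7-dien-1-one | C=C(C)CC[C@H](C=C(C)C)CC=C=O | intermediate
21 | (4R)-3-[(2R,3S)-2,3-dimethyl-5-[(4S)-7-methyl-4-(2-methylprop-1-en-1-yl)oct-7-enoyl]-4-oxo-3,4-dihydro-2H-pyran-6-yl]-4-phenyloxane-2,6-dione (C3 epimers) | O=C1OC(=O)C[C@@H](c2ccccc2)C1C1=C(C(=O)CC[C@@H](C=C(C)C)CCC(C)=C)C(=O)[C@@H](C)[C@@H](C)O1 | intermediate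
22 | (3S)-4-[(2R,3S)-2,3-dimethyl-5-[(4S)-7-methyl-4-(2-methylprop-1-en-1-yl)oct-7-enoyl]-4-oxo-3,4-dihydro-2H-pyran-6-yl]-5-oxo-3-phenylpent-4-enoic acid | OC(=O)C[C@@H](c1ccccc1)C(=C=O)C1=C(C(=O)CC[C@@H](C=C(C)C)CCC(C)=C)C(=O)[C@@H](C)[C@@H](C)O1 | intermediate
23 | (3S)-3-[(2R,3S)-5,7-dihydroxy-2,3-dimethyl-6-[(2S)-5-methyl-2-(2-methylprop-1-en-1-yl)hex-5-en-1-yl]-4-oxo-3,4-dihydro-2H-chromen-8-yl]-3-phenylpropanoic acid | C=C(C)CC[C@H](C=C(C)C)Cc1c(O)c2C(=O)[C@@H](C)[C@@H](C)Oc2c([C@@H](CC(=O)O)c2ccccc2)c1O | intermediate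
24 | 3-methylbut-2-en-1-yl acetate | CC(=O)OCC=C(C)C | starting material
25 | (3S)-3-[(2R,3S,6S)-4-hydroxy-2,3-dimethyl-6-(3-methylbut-2-en-1-yl)-6-[(2S)-5-methyl-2-(2-methylprop-1-en-1-yl)hex-5-en-1-yl]-5,7-dioxo-3,5,6,7-tetrahydro-2H-chromen-8-yl]-3-phenylpropanoic acid | C=C(C)CC[C@H](C=C(C)C)C[C@@]1(CC=C(C)C)C(=O)C2=C(O)[C@@H](C)[C@@H](C)OC2=C([C@@H](CC(=O)O)c2ccccc2)C1=O | target

Total step count: 11. Longest linear sequence: 8 steps (steps 1 to 6, then 10 and 11); steps 7 to 9 are the second branch.

Steps most likely to fail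

Step 10 (the labelled step). The ketene may be captured at oxygen or at C8 instead of C4a, the ring may close through the C5 oxygen to an α-pyranone instead of through C6, the ketene may dimerise, or the base may epimerise C3. The fallback sets out from 19 and 12 and comes back at 23, with each bond made in a separate reaction of known type. Silver-catalysed Wolff rearrangement of 19 in aqueous dioxane (Arndt–Eistert homologation) should give (4S)-7-methyl-4-(2-methylprop-1-en-1-yl)oct-7-enoic acid F1. Oxalyl chloride with catalytic DMF then gives (4S)-7-methyl-4-(2-methylprop-1-en-1-yl)oct-7-enoyl chloride F2. C-acylation of 12 with F2 under MgCl2/Et3N soft enolisation (MeCN, 0 °C) gives 21, which is isolated. A separate soft-enolisation Claisen cyclisation (MgBr2·OEt2, i-Pr2NEt, CH2Cl2, 0 °C → rt) then gives 23.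

Step 11. Facial selectivity at C6 may be poor, or O-prenylation or attack at the substituted allyl terminus may compete. The fallback sets out from 23 and comes back at 25, replacing π-allyl chemistry by chiral ion-pair (phase-transfer) control. Alkylation with prenyl bromide (2.2 equiv) under O-allyl-N-(9-anthracenylmethyl)cinchonidinium bromide and Cs2CO3 in toluene at −20 °C should alkylate C6 and esterify the carboxylate, giving 3-methylbut-2-en-1-yl (3S)-3-[(2R,3S,6S)-4-hydroxy-2,3-dimethyl-6-(3-methylbut-2-en-1-yl)-6-[(2S)-5-methyl-2-(2-methylprop-1-en-1-yl)hex-5-en-1-yl]-5,7-dioxo-3,5,6,7-tetrahydro-2H-chromen-8-yl]-3-phenylpropanoate F3. Pd(PPh3)4 (zerovalent palladium) and morpholine then remove the ester prenyl group and give 25.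

Step 4. The vinylogous C–H acid may be too unreactive toward the iminium ion, may add through the pyranone α-carbon (the later C4a), the aldehyde 9 may undergo aldol follow-up, or facial control may be weak. The fallback sets out from 7 and comes back at 10, with auxiliary control in place of catalyst control. Michael addition of the magnesium enolate of 7 (MgBr2·OEt2, i-Pr2NEt, CH2Cl2) to commercial (4S)-4-benzyl-3-[(E)-3-phenylprop-2-enoyl]-1,3-oxazolidin-2-one (chelated s-cis acceptor, attack opposite the benzyl group) should give tert-butyl (3R)-5-[(4S)-4-benzyl-2-oxo-1,3-oxazolidin-3-yl]-2-[(2R,3S)-2,3-dimethyl-4-oxo-3,4-dihydro-2H-pyran-6-yl]-5-oxo-3-phenylpentanoate F4. Cleavage of the imide with LiOH/H2O2 (THF/H2O, 0 °C) then gives 10.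

Further compounds
F1 | step 10 | (4S)-7-methyl-4-(2-methylprop-1-en-1-yl)oct-7-enoic acid | C=C(C)CC[C@H](C=C(C)C)CCC(=O)O
F2 | step 10 | (4S)-7-methyl-4-(2-methylprop-1-en-1-yl)oct-7-enoyl chloride | C=C(C)CC[C@H](C=C(C)C)CCC(Cl)=O
F3 | step 11 | 3-methylbut-2-en-1-yl (3S)-3-[(2R,3S,6S)-4-hydroxy-2,3-dimethyl-6-(3-methylbut-2-en-1-yl)-6-[(2S)-5-methyl-2-(2-methylprop-1-en-1-yl)hex-5-en-1-yl]-5,7-dioxo-3,5,6,7-tetrahydro-2H-chromen-8-yl]-3-phenylpropanoate | C=C(C)CC[C@H](C=C(C)C)C[C@@]1(CC=C(C)C)C(=O)C2=C(O)[C@@H](C)[C@@H](C)OC2=C([C@@H](CC(=O)OCC=C(C)C)c2ccccc2)C1=O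
F4 | step 4 | tert-butyl (3R)-5-[(4S)-4-benzyl-2-oxo-1,3-oxazolidin-3-yl]-2-[(2R,3S)-2,3-dimethyl-4-oxo-3,4-dihydro-2H-pyran-6-yl]-5-oxo-3-phenylpentanoate | CC(C)(C)OC(=O)C(C1=CC(=O)[C@@H](C)[C@@H](C)O1)[C@@H](CC(=O)N1[C@@H](Cc2ccccc2)COC1=O)c1ccccc1
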